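**Retrosynthetic overview**
- Both rings and four of the five stereocentres come from one intramolecular Diels–Alder reaction of an open-chain (2E,4Z,7E,9E,11E,13E)-hexaenoic acid (dienophile C2=C3, diene C7=C8–C9=C10, new bonds C3–C7 and C2–C10), so the cyclohexene and the cyclopentene close together in the last step.
- The hexaenoic acid is cut at C3–C4 into (E)-3-iodo-2-methylacrylic acid and a (Z)-alkenylstannane that carries the all-E tetraene arm.
- The tetraene arm is unrolled by four E-selective carbonyl olefinations (three Wittig reactions with α-formyl ylides, one Horner–Wadsworth–Emmons reaction) back to a C7 aldehyde.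
- The Z-alkenyl metal comes from a Stork–Zhao iodo-olefination; the only stereocentre carried through (C6, later C1 of the indene) is bought as (S)-Roche ester.

Assumption: 2-(triphenylphosphoranylidene)propanal, 2-(triphenylphosphoranylidene)butanal and (E)-3-iodo-2-methylacrylic acid are taken as catalogue reagents; chain locants C1–C14 in the explanations are those of the open-chain hexaenoic acid (CO2H = C1).

**Route**

Step 1
Reactants: 1 methyl (S)-3-hydroxy-2-methylpropanoate ((S)-Roche ester)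
Product: 2 methyl (S)-3-[(tert-butyldimethylsilyl)oxy]-2-methylpropanoate
Conditions: TBSCl, imidazole, CH2Cl2, 0 °C → rt
Reagents that add atoms: tert-butyldimethylsilyl chloride, CC(C)(C)[Si](C)(C)Cl
Why: Imidazole-assisted silyl ether formation masks the CH2OH end so that the ester end can be taken to the aldehyde, and the purchased stereocentre is not touched.

Step 2
Reactants: 2 methyl (S)-3-[(tert-butyldimethylsilyl)oxy]-2-methylpropanoate
Product: 3 (S)-3-[(tert-butyldimethylsilyl)oxy]-2-methylpropanal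
Conditions: i-Bu2AlH (1.05 equiv), CH2Cl2, −78 °C; MeOH, aq. KNaC4H4O6
Reagents that add atoms: none
Why: Partial ester reduction stops at the tetrahedral aluminium hemiacetal at −78 °C, which releases the α-chiral aldehyde only on work-up, so the stereocentre is not epimerised (used crude at once).

Step 3
Reactants: 3 (S)-3-[(tert-butyldimethylsilyl)oxy]-2-methylpropanal; 4 ethyltriphenylphosphonium iodide
Product: 8 tert-butyl{[(2R,3Z)-4-iodo-2-methylpent-3-en-1-yl]oxy}dimethylsilane, via ethylidene ylide 5 (not isolated), via iodophosphonium salt 6 (not isolated), via iodoethylidene ylide 7 (not isolated)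
Conditions: 4, n-BuLi, THF, rt; I2, −78 °C; NaN(SiMe3)2, −20 °C; then 3, −78 → −20 °C
Reagents that add atoms: ethyltriphenylphosphonium iodide (4), CC[P+](c1ccccc1)(c1ccccc1)c1ccccc1.[I-]; iodine, II
Why: In the Stork–Zhao iodo-Wittig olefination the non-stabilised α-iodo ylide adds under kinetic control at −78 °C to give the (Z)-2-iodoalkene (iodine cis to the chain), the geometry needed for C3 and C6 to be cis in the future cyclopentene.

Step 4
Reactants: 8 tert-butyl{[(2R,3Z)-4-iodo-2-methylpent-3-en-1-yl]oxy}dimethylsilane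
Product: 10 tert-butyldimethyl{[(2R,3Z)-2-methyl-4-(tributylstannyl)pent-3-en-1-yl]oxy}silane, via alkenyllithium 9 (not isolated)
Conditions: t-BuLi (2.1 equiv), Et2O, −78 °C; Bu3SnCl, −78 °C → rt
Reagents that add atoms: tributyltin chloride, CCCC[Sn](Cl)(CCCC)CCCC
Why: Iodine–lithium exchange and stannylation of the configurationally stable alkenyllithium both go with retention, giving a Z-alkenylstannane handle that survives the carbonyl chemistry that follows.

Step 5
Reactants: 10 tert-butyldimethyl{[(2R,3Z)-2-methyl-4-(tributylstannyl)pent-3-en-1-yl]oxy}silane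
Product: 11 (2R,3Z)-2-methyl-4-(tributylstannyl)pent-3-en-1-ol
Conditions: Bu4NF, THF, 0 °C → rt
Reagents that add atoms: none
Why: Fluoride-mediated silyl ether cleavage frees the primary alcohol without touching the alkenyl–tin bond or the allylic stereocentre.

Step 6
Reactants: 11 (2R,3Z)-2-methyl-4-(tributylstannyl)pent-3-en-1-ol; 12 2-(triphenylphosphoranylidene)propanal
Product: 14 (2E,4S,5Z)-2,4-dimethyl-6-(tributylstannyl)hepta-2,5-dienal, via stannyl aldehyde 13 (not isolated)
Conditions: Dess–Martin periodinane, pyridine, CH2Cl2, 0 °C; then 12, 40 °C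
Reagents that add atoms: 2-(triphenylphosphoranylidene)propanal (12), CC(C=O)=P(c1ccccc1)(c1ccccc1)c1ccccc1
Why: Dess–Martin oxidation followed in the same flask by Wittig olefination with the stabilised α-formyl ylide traps the labile α-methyl β,γ-unsaturated aldehyde under buffered neutral conditions (1,3-allylic strain keeps its C–H in the alkene plane, so enolisation is slow) and gives the E-trisubstituted enal.

Step 7
Reactants: 14 (2E,4S,5Z)-2,4-dimethyl-6-(tributylstannyl)hepta-2,5-dienal; 15 2-(triphenylphosphoranylidene)butanal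
Product: 16 (2E,4E,6S,7Z)-2-ethyl-4,6-dimethyl-8-(tributylstannyl)nona-2,4,7-trienal
Conditions: 15, toluene, 90 °C
Reagents that add atoms: 2-(triphenylphosphoranylidene)butanal (15), CCC(C=O)=P(c1ccccc1)(c1ccccc1)c1ccccc1
Why: Wittig olefination with a stabilised α-formyl ylide gives the E-trisubstituted alkene, which puts the ethyl group cis and the new formyl carbon trans to the chain at C9=C10, as the diene terminus requires.

Step 8
Reactants: 16 (2E,4E,6S,7Z)-2-ethyl-4,6-dimethyl-8-(tributylstannyl)nona-2,4,7-trienal; 12 2-(triphenylphosphoranylidene)propanal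
Product: 17 (2E,4E,6E,8S,9Z)-4-ethyl-2,6,8-trimethyl-10-(tributylstannyl)undeca-2,4,6,9-tetraenal
Conditions: 12, toluene, 100 °C
Reagents that add atoms: 2-(triphenylphosphoranylidene)propanal (12), CC(C=O)=P(c1ccccc1)(c1ccccc1)c1ccccc1
Why: A third E-selective Wittig olefination with the stabilised formyl ylide adds the methyl-branched C11=C12 unit, and the temperature stays below the onset of [1,5]-hydrogen shifts.

Step 9
Reactants: 17 (2E,4E,6E,8S,9Z)-4-ethyl-2,6,8-trimethyl-10-(tributylstannyl)undeca-2,4,6,9-tetraenal; 18 diethyl benzylphosphonate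
Product: 20 tributyl[(2Z,4S,5E,7E,9E,11E)-8-ethyl-4,6,10-trimethyl-12-phenyldodeca-2,5,7,9,11-pentaen-2-yl]stannane, via phosphonate carbanion 19 (not isolated)
Conditions: 18, NaN(SiMe3)2, THF, 0 °C; then 17, −78 °C → rt
Reagents that add atoms: diethyl benzylphosphonate (18), CCOP(=O)(Cc1ccccc1)OCC
Why: Horner–Wadsworth–Emmons olefination with the benzylphosphonate anion gives the E-styryl alkene and completes the all-E tetraene, while the alkenylstannane and the in-plane doubly allylic C6–H are left alone at low temperature.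

Step 10
Reactants: 20 tributyl[(2Z,4S,5E,7E,9E,11E)-8-ethyl-4,6,10-trimethyl-12-phenyldodeca-2,5,7,9,11-pentaen-2-yl]stannane; 21 (2E)-3-iodo-2-methylprop-2-enoic acid
Product: 23 (1R,3aR,4R,5S,7aS)-5-ethyl-1,3,4,7-tetramethyl-5-[(1E,3E)-2-methyl-4-phenylbuta-1,3-dien-1-yl]-3a,4,5,7a-tetrahydro-1H-indene-4-carboxylic acid, via hexaenoic acid 22 (not isolated)
Conditions: 21, CuO2C(C4H3S) (copper thiophene-2-carboxylate), NMP, 0 °C → rt; then BHT, 70 °C
Reagents that add atoms: (2E)-3-iodo-2-methylprop-2-enoic acid (21), OC(=O)/C(C)=C/I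
Why: Copper-mediated Stille-type (Liebeskind) coupling tolerates the free acid and joins both alkenes with retention, and the resulting (2E,4Z)-dienoic acid then undergoes the intramolecular Diels–Alder reaction through the CO2H-endo, tether-anti transition state on the diene face fixed by 1,3-allylic strain at the Roche-derived C6, which sets C3a, C4, C5 and C7a (trans ring fusion, C1 methyl anti to the C7a–C7 bond) in one event.

**Compound list**

1 | methyl (S)-3-hydroxy-2-methylpropanoate ((S)-Roche ester) | COC(=O)[C@@H](C)CO | starting material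
2 | methyl (S)-3-[(tert-butyldimethylsilyl)oxy]-2-methylpropanoate | COC(=O)[C@@H](C)CO[Si](C)(C)C(C)(C)C | intermediate
3 | (S)-3-[(tert-butyldimethylsilyl)oxy]-2-methylpropanal | O=C[C@@H](C)CO[Si](C)(C)C(C)(C)C | intermediate
4 | ethyltriphenylphosphonium iodide | CC[P+](c1ccccc1)(c1ccccc1)c1ccccc1.[I-] | starting material
5 | ethylidenetriphenylphosphorane | CC=P(c1ccccc1)(c1ccccc1)c1ccccc1 | intermediate
6 | (1-iodoethyl)triphenylphosphonium iodide | CC(I)[P+](c1ccccc1)(c1ccccc1)c1ccccc1.[I-] | intermediate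
7 | (1-iodoethylidene)triphenylphosphorane | CC(I)=P(c1ccccc1)(c1ccccc1)c1ccccc1 | intermediate
8 | tert-butyl{[(2R,3Z)-4-iodo-2-methylpent-3-en-1-yl]oxy}dimethylsilane | I/C(C)=C\[C@@H](C)CO[Si](C)(C)C(C)(C)C | intermediate
9 | [(2E,4R)-5-[(tert-butyldimethylsilyl)oxy]-4-methylpent-2-en-2-yl]lithium (lithium in the place of iodine, geometry retained) | [Li]/C(C)=C\[C@@H](C)CO[Si](C)(C)C(C)(C)C | intermediate
10 | tert-butyldimethyl{[(2R,3Z)-2-methyl-4-(tributylstannyl)pent-3-en-1-yl]oxy}silane | CCCC[Sn](CCCC)(CCCC)/C(C)=C\[C@@H](C)CO[Si](C)(C)C(C)(C)C | intermediate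
11 | (2R,3Z)-2-methyl-4-(tributylstannyl)pent-3-en-1-ol | CCCC[Sn](CCCC)(CCCC)/C(C)=C\[C@@H](C)CO | intermediate
12 | 2-(triphenylphosphoranylidene)propanal | CC(C=O)=P(c1ccccc1)(c1ccccc1)c1ccccc1 | starting material
13 | (2R,3Z)-2-methyl-4-(tributylstannyl)pent-3-enal | CCCC[Sn](CCCC)(CCCC)/C(C)=C\[C@@H](C)C=O | intermediate
14 | (2E,4S,5Z)-2,4-dimethyl-6-(tributylstannyl)hepta-2,5-dienal | CCCC[Sn](CCCC)(CCCC)/C(C)=C\[C@@H](C)/C=C(C)/C=O | intermediate
15 | 2-(triphenylphosphoranylidene)butanal | CCC(C=O)=P(c1ccccc1)(c1ccccc1)c1ccccc1 | starting material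
16 | (2E,4E,6S,7Z)-2-ethyl-4,6-dimethyl-8-(tributylstannyl)nona-2,4,7-trienal | CCCC[Sn](CCCC)(CCCC)/C(C)=C\[C@@H](C)/C=C(C)/C=C(CC)/C=O | intermediate
17 | (2E,4E,6E,8S,9Z)-4-ethyl-2,6,8-trimethyl-10-(tributylstannyl)undeca-2,4,6,9-tetraenal | CCCC[Sn](CCCC)(CCCC)/C(C)=C\[C@@H](C)/C=C(C)/C=C(CC)/C=C(C)/C=O | intermediate
18 | diethyl benzylphosphonate | CCOP(=O)(Cc1ccccc1)OCC | starting material
19 | sodium diethyl (phenylmethanidyl)phosphonate | CCOP(=O)(OCC)[CH-]c1ccccc1.[Na+] | intermediate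
20 | tributyl[(2Z,4S,5E,7E,9E,11E)-8-ethyl-4,6,10-trimethyl-12-phenyldodeca-2,5,7,9,11-pentaen-2-yl]stannane | CCCC[Sn](CCCC)(CCCC)/C(C)=C\[C@@H](C)/C=C(C)/C=C(CC)/C=C(C)/C=C/c1ccccc1 | intermediate
21 | (2E)-3-iodo-2-methylprop-2-enoic acid | OC(=O)/C(C)=C/I | starting material
22 | (2E,4Z,6S,7E,9E,11E,13E)-10-ethyl-2,4,6,8,12-pentamethyl-14-phenyltetradeca-2,4,7,9,11,13-hexaenoic acid | OC(=O)/C(C)=C/C(C)=C\[C@@H](C)/C=C(C)/C=C(CC)/C=C(C)/C=C/c1ccccc1 | intermediate
23 | (1R,3aR,4R,5S,7aS)-5-ethyl-1,3,4,7-tetramethyl-5-[(1E,3E)-2-methyl-4-phenylbuta-1,3-dien-1-yl]-3a,4,5,7a-tetrahydro-1H-indene-4-carboxylic acid | CC[C@]1(/C=C(C)/C=C/c2ccccc2)C=C(C)[C@H]2[C@H](C)C=C(C)[C@@H]2[C@@]1(C)C(=O)O | target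

**Totals**

Total step count: 10. Longest linear sequence: 10 steps (1 → 23).

**Steps most likely to fail, with fallbacks**

Step 3. The Stork–Zhao olefination usually gives modest yields, and some E-iodide or α-epimerised material can form. The fallback sets out from 3 and comes back at 10. Ramirez dibromo-olefination of 3 (CBr4, PPh3, 2,6-lutidine, CH2Cl2, 0 °C) gives tert-butyl{[(2R)-4,4-dibromo-2-methylbut-3-en-1-yl]oxy}dimethylsilane F1. A trans-selective Negishi mono-methylation (Me2Zn, PdCl2(DPEphos), THF) replaces only the bromine trans to the chain and gives tert-butyl{[(2R,3Z)-4-bromo-2-methylpent-3-en-1-yl]oxy}dimethylsilane F2. Bromine–lithium exchange with t-BuLi and a Bu3SnCl quench then give 10 without passing through 8.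

Step 6. The aldehyde 13 is α-chiral and β,γ-unsaturated, and the formyl ylide reacts slowly, so epimerisation, alkene migration or protodestannylation can compete. The fallback sets out from 11 and comes back at 14. The Dess–Martin oxidation is run at 0 °C with ethyl 2-(triphenylphosphoranylidene)propanoate already in the flask; this more reactive ester ylide traps 13 as it forms and gives ethyl (2E,4S,5Z)-2,4-dimethyl-6-(tributylstannyl)hepta-2,5-dienoate F3. Reduction with i-Bu2AlH at −78 °C gives (2E,4S,5Z)-2,4-dimethyl-6-(tributylstannyl)hepta-2,5-dien-1-ol F4, and MnO2 in CH2Cl2 oxidises this allylic alcohol to 14.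

Step 10. The stannane is hindered, and the cycloaddition builds two adjacent quaternary carbons; its endo/exo ratio is not guaranteed, and temperatures above about 100 °C would invite [1,5]-hydrogen shifts. The fallback sets out from 20 and comes back at 23. Coupling of 20 with (E)-3-iodo-2-methylprop-2-en-1-ol (Pd(PPh3)4, copper thiophene-2-carboxylate, DMF) gives (2E,4Z,6S,7E,9E,11E,13E)-10-ethyl-2,4,6,8,12-pentamethyl-14-phenyltetradeca-2,4,7,9,11,13-hexaen-1-ol F5. MnO2 oxidation gives (2E,4Z,6S,7E,9E,11E,13E)-10-ethyl-2,4,6,8,12-pentamethyl-14-phenyltetradeca-2,4,7,9,11,13-hexaenal F6. Its more reactive enal dienophile cyclises under Me2AlCl at −78 to −20 °C, with stronger carbonyl-endo control, to (1R,3aR,4R,5S,7aS)-5-ethyl-1,3,4,7-tetramethyl-5-[(1E,3E)-2-methyl-4-phenylbuta-1,3-dien-1-yl]-3a,4,5,7a-tetrahydro-1H-indene-4-carbaldehyde F7. Pinnick oxidation (NaClO2, NaH2PO4, 2-methylbut-2-ene, t-BuOH/H2O) then gives 23.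

**Further compounds**

F1 | step 3 | tert-butyl{[(2R)-4,4-dibromo-2-methylbut-3-en-1-yl]oxy}dimethylsilane | BrC(Br)=C[C@@H](C)CO[Si](C)(C)C(C)(C)C
F2 | step 3 | tert-butyl{[(2R,3Z)-4-bromo-2-methylpent-3-en-1-yl]oxy}dimethylsilane | Br/C(C)=C\[C@@H](C)CO[Si](C)(C)C(C)(C)C
F3 | step 6 | ethyl (2E,4S,5Z)-2,4-dimethyl-6-(tributylstannyl)hepta-2,5-dienoate | CCCC[Sn](CCCC)(CCCC)/C(C)=C\[C@@H](C)/C=C(C)/C(=O)OCC
F4 | step 6 | (2E,4S,5Z)-2,4-dimethyl-6-(tributylstannyl)hepta-2,5-dien-1-ol | CCCC[Sn](CCCC)(CCCC)/C(C)=C\[C@@H](C)/C=C(C)/CO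
F5 | step 10 | (2E,4Z,6S,7E,9E,11E,13E)-10-ethyl-2,4,6,8,12-pentamethyl-14-phenyltetradeca-2,4,7,9,11,13-hexaen-1-ol | OC/C(C)=C/C(C)=C\[C@@H](C)/C=C(C)/C=C(CC)/C=C(C)/C=C/c1ccccc1
F6 | step 10 | (2E,4Z,6S,7E,9E,11E,13E)-10-ethyl-2,4,6,8,12-pentamethyl-14-phenyltetradeca-2,4,7,9,11,13-hexaenal | O=C/C(C)=C/C(C)=C\[C@@H](C)/C=C(C)/C=C(CC)/C=C(C)/C=C/c1ccccc1
F7 | step 10 | (1R,3aR,4R,5S,7aS)-5-ethyl-1,3,4,7-tetramethyl-5-[(1E,3E)-2-methyl-4-phenylbuta-1,3-dien-1-yl]-3a,4,5,7a-tetrahydro-1H-indene-4-carbaldehyde | CC[C@]1(/C=C(C)/C=C/c2ccccc2)C=C(C)[C@H]2[C@H](C)C=C(C)[C@@H]2[C@@]1(C)C=O
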